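# Proposed synthesis of 4'''-hydroxytrianguletin (26) by a cyclobutenone–ynol ether benzannulation of ring D

## The problem

Compound 26 is an achiral hybrid of two polyphenols. A kaempferide-type flavonol (rings A, B and C) is joined through a single CH2 group from C8 of ring A to D1 of a fully substituted acylphloroglucinol ring D, whose 3-arylpropanoyl chain ends in the phenol ring E. There is no stereocentre, so the whole difficulty is positional. The bridge must sit at C8 and not C6 of ring A. On ring D, three oxygens in a 1,3,5 relationship must end as two free hydroxyls (D2, D4) flanking the acyl group (D3) and one methyl ether (D6) between the bridge carbon and the D5 methyl group. Joining two phloroglucinol-type rings by electrophilic substitution gives little means of telling D1 from D3 or C8 from C6, and tends to over-alkylate. The free flavonol and the polyphenolic rings are oxidised easily under base and air, the electron-rich diarylmethane can be split by strong acid, and the two aryl methyl ethers (4' and D6) must survive the final deprotection; this points to benzyl ethers and a hydrogenolytic finish. The feature that opens the key step is the pattern D2-OH / D1-C / D6-OMe with D3 as a position that can be C–H before acylation. That is the resorcinol monoether pattern formed when a vinylketene and an ynol ether combine, with D2, D3, D4 and D5 from a cyclobutenone and D1 and D6 from the alkyne. Ring D can therefore be grown on a CH2 group already fixed at C8, and its three oxygens emerge as OH, OMe and OBn, already differentiated.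

## Retrosynthesis

**26 to 25.** The six O–benzyl bonds (3-, 5-, 7-O of the flavonol, D2-O, D4-O and the ring E oxygen) are cut last. One hydrogenolysis over Pd/C removes them all and leaves both methyl ethers, the flavonol, the diaryl ketone and the bridge alone. Acidic or Lewis acidic global deprotection is avoided because it would endanger the D6 methyl ether and the bridge.

**25 to 20 and 23.** The D3–C(=O) bond is cut. D3 is the only C–H of ring D, lies between two oxygens and para to the third, and is the most nucleophilic carbon in the molecule. The acyl group cannot be carried through the ring synthesis, because the cyclobutenone carbon that becomes D3 must be CH2 for the annulation product to aromatise. The forward reaction is a Friedel–Crafts acylation through the mixed trifluoroacetic anhydride 24 of acid 23, with no metal halide. A chelating Lewis acid such as TiCl4 would bind the C4 carbonyl and the peri 5-benzyloxy group of the flavone and cleave that ether. For the same reason the D2 phenol of 19 is first capped as its benzyl ether (20), so that the acylating agent meets no free hydroxyl and one defined product results. Acid 23 comes from 3-(4-hydroxyphenyl)propanoic acid 21 by benzylation.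

**19 to 9 and 14.** This is the key disconnection. Bonds D1–D2, D5–D6 and D2–D3 are cut, which takes ring D apart into the four-carbon cyclobutenone 14 and the two alkyne carbons of ynol ether 9. The neighbouring cut, at CH2–D1 or CH2–C8, would require an electrophilic union of two electron-rich rings with the D1/D3 and C8/C6 ambiguities described above. The annulation instead builds ring D around a CH2 group that is already attached to C8. The precursors are far simpler: a hexasubstituted arene is exchanged for a small enone and a disubstituted alkyne. The forward reaction must give one orientation of the ketene–alkyne cycloaddition, and the cyclobutenone must open thermally even though its 3-alkoxy group stabilises it as a vinylogous ester.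

**9 to 5 and 8.** The CH2–C(sp) bond is cut. A free alkoxyacetylide would be the classical nucleophile, but it is basic and could add to the flavone carbonyl. A neutral Stille coupling of the benzylic bromide 5 with the stannane 8 avoids this. Stannane 8 is made from chloroacetaldehyde dimethyl acetal 6 through lithium methoxyacetylide 7 and can be distilled free of amine and methoxide. A methyl ynol ether is chosen because it becomes the D6 methoxy group directly and, having no β-hydrogen, cannot lose ketene by a retro-ene path on heating.

**5 back to 1.** The C8–CH2 bond is traced through alcohol 4 to iodide 3, and the C8–I bond to the tribenzyl ether 2 of commercial kaempferide 1. Full O-alkylation is what directs the electrophile to C8; with a free 5-hydroxyl, C6 would be attacked. Rings A, B and C and the 3-oxygen are thus bought, not made.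

**14 to 13, and 13 to 11 and 12.** The benzyl vinylogous ester 14 is traced to the ethyl analogue 13 by alkoxy exchange. Compound 13 is the cycloadduct of 1-ethoxyprop-1-yne 11 with ketene 12, generated from acetone 10. The same alkyne polarisation that controls the key step places the methyl group at C2 and the alkoxy group at C3.

## Roads not taken

**Alternative 1:** The cut is through ring C (C4a–C4, C4–C3 and O1–C2). In the forward direction the iodophenol A1, which already carries ring D on its CH2 group, would be coupled with carbon monoxide and 4-ethynylanisole A2 using PdCl2(PPh3)2 and diethylamine. The resulting ortho-hydroxyaryl ynone would close to the flavone A3.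
- Merits: the step is convergent, catalytic, and rests on very reliable chemistry for flavones. In robustness of the key step it is better than an annulation that uses a donor-substituted cyclobutenone.
- Weak points: A3 is a flavone with C3–H, so the 3-hydroxyl must be introduced late by oxidation, on a molecule with an enolisable aryl ketone and an oxidisable diarylmethane. The hexasubstituted ring D and its link to the correct ring A carbon must already exist in A1, which returns the problem to the electrophilic union of two phloroglucinol rings. An iodophloroglucinol adds slowly to zerovalent palladium and loses iodine easily, and five-membered (aurone) closure competes with the six-membered one.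
- Comparison: the chosen plan has a less certain key step. Against that, it buys rings A, B and C with the 3-oxygen in place and spends its key step on ring D, where the real difficulty lies.

**Alternative 2:** The cut is through ring A (CH2–C8 and C6–C7). Irradiation of the diazo ketone A4 would expel nitrogen and the ring D benzyl group would migrate to the diazo carbon (Wolff rearrangement). The ketene would then close by 6π electrocyclization onto the silyl enol ether, giving the 7-phenol A5.
- Merits: the bridge is delivered to C8 within the molecule, so the C6/C8 question never arises. On this point it is more secure than the C8 iodination the chosen plan relies on. The ring-forming event is mechanistically close to the chosen key step.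
- Weak points: A4 is a fully substituted 4-pyranone bearing both a diazo ketone and a silyl dienol ether, and is long to assemble. The photolysis must proceed in a molecule that also holds a 3-alkoxy-2-arylpyranone and an aryl ketone, both photoactive. Ring D with all six substituents has to be made beforehand by other means. Ring A is rebuilt although it is available in 1.
- Comparison: the chosen plan sets a short sequence from a purchasable flavonol against the better positional certainty of this route, and it solves ring D instead of ring A.

**Alternative 3:** The cut is the D3–D4 bond of ring D, read as a polyketide. With Mg(OMe)2 in methanol the triketo ester A6 would undergo a Claisen condensation of its C6 enolate onto the ester carbon and enolise to the trihydroxy acyl ring of A7.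
- Merits: the acyl chain is built into the ring, so no late acylation is needed. In this respect the route is better than the chosen one. The D6 hydroxyl of A7, para to the ketone and not chelated, should be the one that is methylated preferentially.
- Weak points: A6 is a doubly branched 3,5,7-triketo ester. It would have to be made by polyanion chemistry that the flavone is unlikely to tolerate, or by alkylating a chain with three competing active methylene groups. Its cyclisation can take aldol, Claisen or pyrone-forming courses, and branching at C2 and C4 slows the desired one. The final methylation must avoid the second and third hydroxyls and dearomatising C-methylation.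
- Comparison: the chosen plan pays for its late acylation with two extra operations. In return it uses stable, well-defined precursors and obtains the oxygen differentiation from the annulation itself, without a selective methylation.

Key step: step 9

## Route

Remark: 26 is achiral; the only stereocentre that appears on the route, the quaternary carbon of the transient cyclobutenone 16, is formed racemic and erased in the same flask, so no step has to control configuration.

Step 1
Reactants: 1 kaempferide
Product: 2 3,5,7-tris(benzyloxy)-2-(4-methoxyphenyl)-4H-chromen-4-one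
Conditions: BnBr (4.5 equiv), K2CO3 (6 equiv), DMF, 70 °C
Reagents that add atoms: benzyl bromide, BrCc1ccccc1
Why: Williamson etherification; the 7- and 3-hydroxyls react readily and the chelated 5-hydroxyl follows with excess reagent and heat, as is routine for perbenzylation of 5-hydroxyflavonols.

Step 2
Reactants: 2 3,5,7-tris(benzyloxy)-2-(4-methoxyphenyl)-4H-chromen-4-one
Product: 3 3,5,7-tris(benzyloxy)-8-iodo-2-(4-methoxyphenyl)-4H-chromen-4-one
Conditions: NIS (1.1 equiv), TFA (0.2 equiv), CH2Cl2–MeCN, 0 °C to rt, dark
Reagents that add atoms: N-iodosuccinimide, O=C1CCC(=O)N1I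
Why: Electrophilic aromatic iodination; in 5,7-dialkoxyflavones the established site is C8 (para to the 5-oxygen, ortho to the 7-oxygen), C6 being favoured only when the 5-hydroxyl is free, and ring B is deactivated by the pyranone.

Step 3
Reactants: 3 3,5,7-tris(benzyloxy)-8-iodo-2-(4-methoxyphenyl)-4H-chromen-4-one
Product: 4 3,5,7-tris(benzyloxy)-8-(hydroxymethyl)-2-(4-methoxyphenyl)-4H-chromen-4-one
Conditions: Bu3SnCH2OH (1.5 equiv), Pd(PPh3)4 (10 mol%), 1,4-dioxane, 100 °C
Reagents that add atoms: (tributylstannyl)methanol, CCCC[Sn](CCCC)(CCCC)CO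
Why: Migita–Kosugi–Stille hydroxymethylation of an aryl iodide; 8-iodoflavones are competent cross-coupling partners and the neutral conditions leave the benzyl ethers and the pyranone untouched.

Step 4
Reactants: 4 3,5,7-tris(benzyloxy)-8-(hydroxymethyl)-2-(4-methoxyphenyl)-4H-chromen-4-one
Product: 5 3,5,7-tris(benzyloxy)-8-(bromomethyl)-2-(4-methoxyphenyl)-4H-chromen-4-one
Conditions: CBr4 (1.3 equiv), PPh3 (1.4 equiv), CH2Cl2, 0 °C; used without storage
Reagents that add atoms: carbon tetrabromide, BrC(Br)(Br)Br
Why: Appel bromination of a benzylic alcohol under neutral conditions; the ortho and para alkoxy groups are tied into the vinylogous ester of the chromenone, so the bromide should be reactive but handleable if used cold and promptly.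

Step 5
Reactants: 6 chloroacetaldehyde dimethyl acetal
Product: 8 tributyl(methoxyethynyl)stannane, via lithium methoxyacetylide 7 (not isolated)
Conditions: LiNEt2 (3.1 equiv, from Et2NH and n-BuLi), THF, 0 °C to rt; then Bu3SnCl, −78 °C to rt; filtration, distillation
Reagents that add atoms: tributyltin chloride, CCCC[Sn](Cl)(CCCC)CCCC
Why: Two successive base-induced eliminations (methanol, then HCl) give methoxyacetylene, which is deprotonated in the same flask, and the acetylide substitutes chloride at tin; this mirrors the standard preparation of the ethoxy analogue, and distillation frees the reagent from amine and methoxide.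

Step 6
Reactants: 5 3,5,7-tris(benzyloxy)-8-(bromomethyl)-2-(4-methoxyphenyl)-4H-chromen-4-one; 8 tributyl(methoxyethynyl)stannane
Product: 9 3,5,7-tris(benzyloxy)-2-(4-methoxyphenyl)-8-(3-methoxyprop-2-yn-1-yl)-4H-chromen-4-one
Conditions: Pd2(dba)3 (2.5 mol%), P(2-furyl)3 (10 mol%), THF, 50 °C; chromatography on Et3N-deactivated silica
Reagents that add atoms: none
Why: Stille benzyl–alkynyl coupling; benzylic bromides add quickly to the palladium catalyst and the alkynyl group is the fastest to transfer from tin, while the neutral medium spares the flavone carbonyl (which a free acetylide could attack) and the acid-sensitive ynol ether.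

Step 7
Reactants: 10 acetone; 11 1-ethoxyprop-1-yne
Product: 13 3-ethoxy-2-methylcyclobut-2-en-1-one, via ketene 12 (not isolated)
Conditions: ketene generator (pyrolysis of acetone, ca. 700 °C), gas stream passed into 11 in CH2Cl2, 0 °C to rt
Reagents that add atoms: none
Why: Ketene–ynol ether [2+2] cycloaddition; the ketene carbonyl carbon bonds to the nucleophilic methyl-bearing alkyne carbon, which places methyl at C2 and ethoxy at C3, as known for ketene with alkoxyalkynes.

Step 8
Reactants: 13 3-ethoxy-2-methylcyclobut-2-en-1-one
Product: 14 3-(benzyloxy)-2-methylcyclobut-2-en-1-one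
Conditions: BnOH (3 equiv), camphorsulfonic acid (5 mol%), toluene, 50 °C, reduced pressure (ethanol removed)
Reagents that add atoms: benzyl alcohol, OCc1ccccc1
Why: Acid-catalysed alkoxy exchange of a vinylogous ester by addition–elimination at C3, driven by removal of ethanol, as with 3-alkoxyenones and squarate esters.

Step 9
Reactants: 9 3,5,7-tris(benzyloxy)-2-(4-methoxyphenyl)-8-(3-methoxyprop-2-yn-1-yl)-4H-chromen-4-one; 14 3-(benzyloxy)-2-methylcyclobut-2-en-1-one
Product: 19 3,5,7-tris(benzyloxy)-8-{[4-(benzyloxy)-6-hydroxy-2-methoxy-3-methylphenyl]methyl}-2-(4-methoxyphenyl)-4H-chromen-4-one (ring D: D2 OH; D3 H; D4 OBn; D5 CH3; D6 OMe), via vinylketene 15 (not isolated), via vinylcyclobutenone 16 (not isolated), via dienylketene 17 (not isolated), via cyclohexadienone 18 (not isolated)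
Conditions: 14 (2 equiv), dry toluene, 110 °C, sealed tube, argon; then K2CO3, MeOH–THF, rt
Reagents that add atoms: none
Why: Thermal four-electron conrotatory opening of 14 gives vinylketene 15, whose electrophilic carbonyl carbon is attacked by the nucleophilic β-carbon of ynol ether 9 (the carbon bearing the flavonylmethyl group) in a [2+2] cycloaddition that forms bonds D1–D2 and D5–D6 and gives the 4-vinylcyclobutenone 16. Reversible opening of 16 gives dienylketene 17, and only the isomer with the benzyloxyvinyl group cis to the ketene reacts on: its 6π electrocyclization forms bond D2–D3 and closes ring D as cyclohexadienone 18, which tautomerises irreversibly to phenol 19. This is the Danheiser benzannulation of a cyclobutenone with an alkoxyalkyne; the closest analogy for the donor-substituted partner is the squarate-derived 3-alkoxycyclobutenones, which open to vinylketenes in this temperature range. Ring D is therefore closed by a pericyclic 6π ring closure and not by a polar cyclisation. The quaternary carbon of 16 is the only stereocentre formed; it is racemic and is erased when 16 opens. The selectivity required is the orientation of the [2+2] step, secured by the polarisation of the ynol ether (its oxygen-bearing carbon bonds to the ketene α-carbon); this puts the new hydroxyl at D2 next to the bridge, methoxy at D6, methyl at D5, benzyloxy at D4 and leaves D3 as C–H. A methyl ynol ether has no β-hydrogen for retro-ene loss, the flavone and benzyl ethers are inert to neutral heating, and the brief methanolysis returns any phenol acylated by excess 15.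

Step 10
Reactants: 19 3,5,7-tris(benzyloxy)-8-{[4-(benzyloxy)-6-hydroxy-2-methoxy-3-methylphenyl]methyl}-2-(4-methoxyphenyl)-4H-chromen-4-one
Product: 20 3,5,7-tris(benzyloxy)-8-{[4,6-bis(benzyloxy)-2-methoxy-3-methylphenyl]methyl}-2-(4-methoxyphenyl)-4H-chromen-4-one
Conditions: BnBr (1.5 equiv), K2CO3, DMF, 40 °C
Reagents that add atoms: benzyl bromide, BrCc1ccccc1
Why: Williamson etherification of the only free hydroxyl; it removes the site of O-acylation before the next step and makes D2 and D4 identical in protection.

Step 11
Reactants: 21 3-(4-hydroxyphenyl)propanoic acid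
Product: 23 3-[4-(benzyloxy)phenyl]propanoic acid, via benzyl ester 22 (not isolated)
Conditions: BnBr (2.3 equiv), K2CO3, DMF, 60 °C; then NaOH, MeOH–H2O, 60 °C; HCl work-up
Reagents that add atoms: benzyl bromide, BrCc1ccccc1
Why: Double O-benzylation (phenoxide and carboxylate) followed by saponification of the benzyl ester in the same flask; both are standard.

Step 12
Reactants: 20 3,5,7-tris(benzyloxy)-8-{[4,6-bis(benzyloxy)-2-methoxy-3-methylphenyl]methyl}-2-(4-methoxyphenyl)-4H-chromen-4-one; 23 3-[4-(benzyloxy)phenyl]propanoic acid
Product: 25 3,5,7-tris(benzyloxy)-8-({2,4-bis(benzyloxy)-3-{3-[4-(benzyloxy)phenyl]propanoyl}-6-methoxy-5-methylphenyl}methyl)-2-(4-methoxyphenyl)-4H-chromen-4-one, via mixed anhydride 24 (not isolated)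
Conditions: 23 (1.5 equiv), (CF3CO)2O (3 equiv), CH2Cl2, 0 °C to rt
Reagents that add atoms: none
Why: Friedel–Crafts acylation by the acyl trifluoroacetate, as known for 1,3,5-trialkoxybenzenes; D3 is the only C–H of a trialkoxy-dialkyl ring and far more nucleophilic than C6 of ring A (conjugated to the C4 carbonyl), ring B or the benzyl rings, and the absence of a chelating metal halide keeps the 5-benzyloxy group and the other benzyl ethers intact.

Step 13
Reactants: 25 3,5,7-tris(benzyloxy)-8-({2,4-bis(benzyloxy)-3-{3-[4-(benzyloxy)phenyl]propanoyl}-6-methoxy-5-methylphenyl}methyl)-2-(4-methoxyphenyl)-4H-chromen-4-one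
Product: 26 4'''-hydroxytrianguletin
Conditions: H2 (1 atm), 10% Pd/C, THF–MeOH, rt
Reagents that add atoms: none
Why: Hydrogenolysis of six aryl benzyl ethers; methyl ethers, the flavonol, the doubly ortho-oxygenated aryl ketone and the diarylmethane are not reduced at atmospheric pressure if the reaction is stopped at full debenzylation.

## Compound list

1 | kaempferide (3,5,7-trihydroxy-2-(4-methoxyphenyl)-4H-chromen-4-one) | COc1ccc(-c2oc3cc(O)cc(O)c3c(=O)c2O)cc1 | starting material
2 | 3,5,7-tris(benzyloxy)-2-(4-methoxyphenyl)-4H-chromen-4-one | COc1ccc(-c2oc3cc(OCc4ccccc4)cc(OCc4ccccc4)c3c(=O)c2OCc2ccccc2)cc1 | intermediate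
3 | 3,5,7-tris(benzyloxy)-8-iodo-2-(4-methoxyphenyl)-4H-chromen-4-one | COc1ccc(-c2oc3c(I)c(OCc4ccccc4)cc(OCc4ccccc4)c3c(=O)c2OCc2ccccc2)cc1 | intermediate
4 | 3,5,7-tris(benzyloxy)-8-(hydroxymethyl)-2-(4-methoxyphenyl)-4H-chromen-4-one | COc1ccc(-c2oc3c(CO)c(OCc4ccccc4)cc(OCc4ccccc4)c3c(=O)c2OCc2ccccc2)cc1 | intermediate
5 | 3,5,7-tris(benzyloxy)-8-(bromomethyl)-2-(4-methoxyphenyl)-4H-chromen-4-one | COc1ccc(-c2oc3c(CBr)c(OCc4ccccc4)cc(OCc4ccccc4)c3c(=O)c2OCc2ccccc2)cc1 | intermediate
6 | chloroacetaldehyde dimethyl acetal (2-chloro-1,1-dimethoxyethane) | COC(CCl)OC | starting material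
7 | lithium methoxyacetylide (not isolated) | [Li]C#COC | intermediate
8 | tributyl(methoxyethynyl)stannane | CCCC[Sn](CCCC)(CCCC)C#COC | intermediate
9 | 3,5,7-tris(benzyloxy)-2-(4-methoxyphenyl)-8-(3-methoxyprop-2-yn-1-yl)-4H-chromen-4-one | COC#CCc1c(OCc2ccccc2)cc(OCc2ccccc2)c2c1oc(-c1ccc(OC)cc1)c(OCc1ccccc1)c2=O | intermediate
10 | acetone | CC(C)=O | starting material
11 | 1-ethoxyprop-1-yne | CCOC#CC | starting material
12 | ketene (not isolated) | C=C=O | intermediate
13 | 3-ethoxy-2-methylcyclobut-2-en-1-one | CCOC1=C(C)C(=O)C1 | intermediate
14 | 3-(benzyloxy)-2-methylcyclobut-2-en-1-one | CC1=C(OCc2ccccc2)CC1=O | intermediate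
15 | 3-(benzyloxy)-2-methylbuta-1,3-dien-1-one (vinylketene, not isolated) | O=C=C(C)C(=C)OCc1ccccc1 | intermediate
16 | 4-[1-(benzyloxy)ethenyl]-3-methoxy-4-methyl-2-{[3,5,7-tris(benzyloxy)-2-(4-methoxyphenyl)-4-oxo-4H-chromen-8-yl]methyl}cyclobut-2-en-1-one (racemic, not isolated) | O=C1C(Cc2c(OCc3ccccc3)cc(OCc3ccccc3)c3c2oc(-c2ccc(OC)cc2)c(OCc2ccccc2)c3=O)=C(OC)C1(C)C(=C)OCc1ccccc1 | intermediate
17 | (3E)-5-(benzyloxy)-3-methoxy-4-methyl-2-{[3,5,7-tris(benzyloxy)-2-(4-methoxyphenyl)-4-oxo-4H-chromen-8-yl]methyl}hexa-1,3,5-trien-1-one (dienylketene, not isolated) | O=C=C(Cc1c(OCc2ccccc2)cc(OCc2ccccc2)c2c1oc(-c1ccc(OC)cc1)c(OCc1ccccc1)c2=O)/C(OC)=C(C)\C(=C)OCc1ccccc1 | intermediate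
18 | 5-(benzyloxy)-3-methoxy-4-methyl-2-{[3,5,7-tris(benzyloxy)-2-(4-methoxyphenyl)-4-oxo-4H-chromen-8-yl]methyl}cyclohexa-2,4-dien-1-one (not isolated) | O=C1CC(OCc2ccccc2)=C(C)C(OC)=C1Cc1c(OCc2ccccc2)cc(OCc2ccccc2)c2c1oc(-c1ccc(OC)cc1)c(OCc1ccccc1)c2=O | intermediate
19 | 3,5,7-tris(benzyloxy)-8-{[4-(benzyloxy)-6-hydroxy-2-methoxy-3-methylphenyl]methyl}-2-(4-methoxyphenyl)-4H-chromen-4-one | COc1ccc(-c2oc3c(Cc4c(O)cc(OCc5ccccc5)c(C)c4OC)c(OCc4ccccc4)cc(OCc4ccccc4)c3c(=O)c2OCc2ccccc2)cc1 | intermediate
20 | 3,5,7-tris(benzyloxy)-8-{[4,6-bis(benzyloxy)-2-methoxy-3-methylphenyl]methyl}-2-(4-methoxyphenyl)-4H-chromen-4-one | COc1ccc(-c2oc3c(Cc4c(OCc5ccccc5)cc(OCc5ccccc5)c(C)c4OC)c(OCc4ccccc4)cc(OCc4ccccc4)c3c(=O)c2OCc2ccccc2)cc1 | intermediate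
21 | 3-(4-hydroxyphenyl)propanoic acid | OC(=O)CCc1ccc(O)cc1 | starting material
22 | benzyl 3-[4-(benzyloxy)phenyl]propanoate (not isolated) | O=C(CCc1ccc(OCc2ccccc2)cc1)OCc1ccccc1 | intermediate
23 | 3-[4-(benzyloxy)phenyl]propanoic acid | OC(=O)CCc1ccc(OCc2ccccc2)cc1 | intermediate
24 | 3-[4-(benzyloxy)phenyl]propanoic trifluoroacetic anhydride (not isolated) | O=C(CCc1ccc(OCc2ccccc2)cc1)OC(=O)C(F)(F)F | intermediate
25 | 3,5,7-tris(benzyloxy)-8-({2,4-bis(benzyloxy)-3-{3-[4-(benzyloxy)phenyl]propanoyl}-6-methoxy-5-methylphenyl}methyl)-2-(4-methoxyphenyl)-4H-chromen-4-one | COc1ccc(-c2oc3c(Cc4c(OCc5ccccc5)c(C(=O)CCc5ccc(OCc6ccccc6)cc5)c(OCc5ccccc5)c(C)c4OC)c(OCc4ccccc4)cc(OCc4ccccc4)c3c(=O)c2OCc2ccccc2)cc1 | intermediate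
26 | 4'''-hydroxytrianguletin (8-({2,4-dihydroxy-3-[3-(4-hydroxyphenyl)propanoyl]-6-methoxy-5-methylphenyl}methyl)-3,5,7-trihydroxy-2-(4-methoxyphenyl)-4H-chromen-4-one) | COc1ccc(-c2oc3c(Cc4c(O)c(C(=O)CCc5ccc(O)cc5)c(O)c(C)c4OC)c(O)cc(O)c3c(=O)c2O)cc1 | target

## Step count and risk

Total step count: 13. Longest linear sequence: 9 steps (steps 1, 2, 3, 4, 6, 9, 10, 12 and 13).

**Step 9 (key step).** The most likely failure is slow ring opening of 14, whose 3-alkoxy group stabilises it as a vinylogous ester. At the temperature then needed, the ynol ether of 9 may be lost to hydration by traces of water, isomerisation to an allenyl ether, or oligomerisation with the ketene before the cycloaddition occurs. The fallback sets out from 9 and generates the same vinylketene without heat. Base-catalysed addition of benzyl alcohol to commercial ethyl 2-methylbuta-2,3-dienoate gives ethyl (E)-3-(benzyloxy)-2-methylbut-2-enoate F1. Saponification gives (E)-3-(benzyloxy)-2-methylbut-2-enoic acid F2, and oxalyl chloride gives (E)-3-(benzyloxy)-2-methylbut-2-enoyl chloride F3. Slow addition of F3 to 9 and triethylamine at room temperature causes 1,4-dehydrochlorination to 15, which is trapped as 16. Gentle warming then takes 16 through 17 and 18 to 19, where the route is rejoined.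

**Step 6.** Transmetalation from tin may be slow. The benzylpalladium intermediate would then homocouple, and the alkynylstannane or the product would be lost by protodestannylation and hydration of the ynol ether. The fallback sets out from 5 and 8 and replaces catalysis by classical substitution. Sodium iodide in acetone converts 5 into 3,5,7-tris(benzyloxy)-8-(iodomethyl)-2-(4-methoxyphenyl)-4H-chromen-4-one F4. Tin–lithium exchange of 8 with methyllithium at −78 °C gives 7 free of amine and methoxide. Alkylation of 7 with F4 in THF–DMPU at low temperature, where substitution at the benzylic iodide should outrun addition to the hindered chromenone carbonyl, returns to the route at 9.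

**Step 12.** Acylation at the position flanked by two benzyloxy groups may be sluggish. The trifluoroacetic acid formed could then cause protonation at D1 and retro-Friedel–Crafts scission of the bridge, or acylation at D1 with loss of the flavonylmethyl group. The fallback sets out from 20 and builds the ketone by carbonyl addition instead. Vilsmeier–Haack formylation (POCl3, DMF) gives 2,6-bis(benzyloxy)-4-methoxy-5-methyl-3-{[3,5,7-tris(benzyloxy)-2-(4-methoxyphenyl)-4-oxo-4H-chromen-8-yl]methyl}benzaldehyde F5. Addition at −78 °C of 2-[4-(benzyloxy)phenyl]ethylmagnesium bromide F6, made from the commercial bromide and magnesium, gives the racemic benzylic carbinol 3,5,7-tris(benzyloxy)-8-({2,4-bis(benzyloxy)-3-{1-hydroxy-3-[4-(benzyloxy)phenyl]propyl}-6-methoxy-5-methylphenyl}methyl)-2-(4-methoxyphenyl)-4H-chromen-4-one F7. Dess–Martin oxidation of F7 returns to the route at 25.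

**Step 8.** Under acid, ring cleavage of the strained vinylogous ester to an acetoacetate may compete with alkoxy exchange, or the exchange may stop short of completion. The fallback sets out from 13 and forms the O–benzyl bond by alkylation. Dilute aqueous acid hydrolyses 13 to 2-methylcyclobutane-1,3-dione F8. Mitsunobu O-alkylation of this vinylogous acid with benzyl alcohol (PPh3, diisopropyl azodicarboxylate) returns to the route at 14.

## Further compounds

F1 | step 9 | ethyl (E)-3-(benzyloxy)-2-methylbut-2-enoate | CCOC(=O)/C(C)=C(C)/OCc1ccccc1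
F2 | step 9 | (E)-3-(benzyloxy)-2-methylbut-2-enoic acid | OC(=O)/C(C)=C(C)/OCc1ccccc1
F3 | step 9 | (E)-3-(benzyloxy)-2-methylbut-2-enoyl chloride | ClC(=O)/C(C)=C(C)/OCc1ccccc1
F4 | step 6 | 3,5,7-tris(benzyloxy)-8-(iodomethyl)-2-(4-methoxyphenyl)-4H-chromen-4-one | COc1ccc(-c2oc3c(CI)c(OCc4ccccc4)cc(OCc4ccccc4)c3c(=O)c2OCc2ccccc2)cc1
F5 | step 12 | 2,6-bis(benzyloxy)-4-methoxy-5-methyl-3-{[3,5,7-tris(benzyloxy)-2-(4-methoxyphenyl)-4-oxo-4H-chromen-8-yl]methyl}benzaldehyde | COc1ccc(-c2oc3c(Cc4c(OCc5ccccc5)c(C=O)c(OCc5ccccc5)c(C)c4OC)c(OCc4ccccc4)cc(OCc4ccccc4)c3c(=O)c2OCc2ccccc2)cc1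
F6 | step 12 | 2-[4-(benzyloxy)phenyl]ethylmagnesium bromide | Br[Mg]CCc1ccc(OCc2ccccc2)cc1
F7 | step 12 | 3,5,7-tris(benzyloxy)-8-({2,4-bis(benzyloxy)-3-{1-hydroxy-3-[4-(benzyloxy)phenyl]propyl}-6-methoxy-5-methylphenyl}methyl)-2-(4-methoxyphenyl)-4H-chromen-4-one (racemic) | COc1ccc(-c2oc3c(Cc4c(OCc5ccccc5)c(C(O)CCc5ccc(OCc6ccccc6)cc5)c(OCc5ccccc5)c(C)c4OC)c(OCc4ccccc4)cc(OCc4ccccc4)c3c(=O)c2OCc2ccccc2)cc1
F8 | step 8 | 2-methylcyclobutane-1,3-dione | CC1C(=O)CC1=O
A1 | alternative 1 | 5-(benzyloxy)-4-iodo-2-({2,4-bis(benzyloxy)-3-{3-[4-(benzyloxy)phenyl]propanoyl}-6-methoxy-5-methylphenyl}methyl)benzene-1,3-diol | Oc1c(I)c(OCc2ccccc2)cc(O)c1Cc1c(OCc2ccccc2)c(C(=O)CCc2ccc(OCc3ccccc3)cc2)c(OCc2ccccc2)c(C)c1OC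
A2 | alternative 1 | 4-ethynylanisole | COc1ccc(C#C)cc1
A3 | alternative 1 | 5-(benzyloxy)-7-hydroxy-2-(4-methoxyphenyl)-8-({2,4-bis(benzyloxy)-3-{3-[4-(benzyloxy)phenyl]propanoyl}-6-methoxy-5-methylphenyl}methyl)-4H-chromen-4-one | COc1ccc(-c2cc(=O)c3c(OCc4ccccc4)cc(O)c(Cc4c(OCc5ccccc5)c(C(=O)CCc5ccc(OCc6ccccc6)cc5)c(OCc5ccccc5)c(C)c4OC)c3o2)cc1
A4 | alternative 2 | 3-(benzyloxy)-5-[1-(tert-butyldimethylsilyloxy)ethenyl]-6-[1-diazo-2-oxo-3-(2,4-bis(benzyloxy)-3-{3-[4-(benzyloxy)phenyl]propanoyl}-6-methoxy-5-methylphenyl)propyl]-2-(4-methoxyphenyl)-4H-pyran-4-one | COc1ccc(-c2oc(C(=[N+]=[N-])C(=O)Cc3c(OCc4ccccc4)c(C(=O)CCc4ccc(OCc5ccccc5)cc4)c(OCc4ccccc4)c(C)c3OC)c(C(=C)O[Si](C)(C)C(C)(C)C)c(=O)c2OCc2ccccc2)cc1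
A5 | alternative 2 | 3-(benzyloxy)-5-(tert-butyldimethylsilyloxy)-7-hydroxy-2-(4-methoxyphenyl)-8-({2,4-bis(benzyloxy)-3-{3-[4-(benzyloxy)phenyl]propanoyl}-6-methoxy-5-methylphenyl}methyl)-4H-chromen-4-one | COc1ccc(-c2oc3c(Cc4c(OCc5ccccc5)c(C(=O)CCc5ccc(OCc6ccccc6)cc5)c(OCc5ccccc5)c(C)c4OC)c(O)cc(O[Si](C)(C)C(C)(C)C)c3c(=O)c2OCc2ccccc2)cc1
A6 | alternative 3 | methyl 9-[4-(benzyloxy)phenyl]-2-methyl-3,5,7-trioxo-4-{[3,5,7-tris(benzyloxy)-2-(4-methoxyphenyl)-4-oxo-4H-chromen-8-yl]methyl}nonanoate (mixture of stereoisomers) | COC(=O)C(C)C(=O)C(Cc1c(OCc2ccccc2)cc(OCc2ccccc2)c2c1oc(-c1ccc(OC)cc1)c(OCc1ccccc1)c2=O)C(=O)CC(=O)CCc1ccc(OCc2ccccc2)cc1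
A7 | alternative 3 | 3,5,7-tris(benzyloxy)-8-({2,4,6-trihydroxy-3-{3-[4-(benzyloxy)phenyl]propanoyl}-5-methylphenyl}methyl)-2-(4-methoxyphenyl)-4H-chromen-4-one | COc1ccc(-c2oc3c(Cc4c(O)c(C(=O)CCc5ccc(OCc6ccccc6)cc5)c(O)c(C)c4O)c(OCc4ccccc4)cc(OCc4ccccc4)c3c(=O)c2OCc2ccccc2)cc1
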